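The route disconnects the CH2–CH(aryl) bond of the seven-membered ring (ring D): the bond between the benzylic CH2 on the central benzene ring A and the methine that carries the 2,4-dihydroxyphenyl group and sits on resorcinol ring C. Both carbons are benzylic and of like (electrophilic) polarity, so they are joined reductively. A benzyl/benzhydryl dibromide, made in the flask from a diol, is reduced by SmI2 to a radical pair that closes ring D and sets the methine configuration under control of C-3 of dihydrofuran ring B. The precursor is an open bis(dihydrobenzofuran) assembled by two enantioselective rhodium-carbene C–H insertions.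

Key step: step 15

Labels: ring A = central benzene ring; ring B = dihydrofuran carrying the 4-oxygenated phenyl group on C-2; ring C = 3,5-dioxygenated benzene ring on C-3 of ring B; ring D = seven-membered ring; ring E = dihydrofuran carrying the 2,4-dioxygenated phenyl group on C-2 and the 3,5-dioxygenated phenyl group on C-3. Target configuration: ring B (2R,3R), ring D methine (R), ring E (2S,3S).

Catalyst: Rh2(PTAD)4 is dirhodium tetrakis[(1-adamantyl)(phthalimido)acetate], a carboxylate dimer of divalent rhodium.

Whichever enantiomer of Rh2(PTAD)4 delivers the (2R,3S)-cis ring E is taken in step 8, and the one that delivers the mirror-image sense in step 12.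

Step 1
Reactants: 1 3,5-dihydroxybenzyl alcohol; 2 4-methoxybenzyl chloride
Product: 3 [3,5-bis(4-methoxybenzyloxy)phenyl]methanol
Conditions: 2 (2.2 equiv), K2CO3, KI (cat.), DMF, 60 °C
Reagents that add atoms: 4-methoxybenzyl chloride (the second of the two equivalents of 2), COc1ccc(CCl)cc1
Why: Twofold Williamson etherification, in which only the two acidic phenols are alkylated under carbonate conditions, each by one equivalent of 2, while the benzylic alcohol stays free.

Step 2
Reactants: 3 [3,5-bis(4-methoxybenzyloxy)phenyl]methanol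
Product: 4 tert-butyldimethylsilyl ether of 3
Conditions: TBSCl, imidazole, CH2Cl2, rt
Reagents that add atoms: tert-butyldimethylsilyl chloride, CC(C)(C)[Si](C)(C)Cl
Why: Standard silylation of the primary alcohol, which shields the benzylic oxygen from the later organolithium, oxidation and carbene steps.

Step 3
Reactants: 4 silyl ether
Product: 5 2,6-dibromo derivative of 4 (bromine on both ring A positions ortho to the CH2OTBS group)
Conditions: 1,3-dibromo-5,5-dimethylhydantoin (1.05 equiv), MeCN, 0 °C to rt
Reagents that add atoms: 1,3-dibromo-5,5-dimethylhydantoin, CC1(C)C(=O)N(Br)C(=O)N1Br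
Why: Electrophilic aromatic bromination, in which the reagent transfers both of its bromine atoms and the two ring A positions next to the CH2OTBS group (each ortho to one and para to the other alkoxy group) should react well before the position between the two oxygens and before the anisole-type rings of the 4-methoxybenzyl groups.

Step 4
Reactants: 5 dibromide; 6 3,5-dimethoxybenzoyl chloride
Product: 8 bromo diaryl ketone, via aryllithium 7 (not isolated)
Conditions: n-BuLi (1.0 equiv), THF, −78 °C; then cannulation into 6, THF, −78 °C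
Reagents that add atoms: none
Why: Bromine–lithium exchange at one of the two equivalent bromides followed by acylation of the aryllithium (inverse addition) should stop at the ketone, because a second addition to the di-ortho-substituted carbonyl group is sterically blocked.

Step 5
Reactants: 8 bromo diaryl ketone
Product: 9 ortho-hydroxy ketone (phenol next to the carbonyl group free, remote 4-methoxybenzyl ether kept)
Conditions: MgBr2·OEt2, toluene/Et2O, rt to 40 °C
Reagents that add atoms: none
Why: Chelation-controlled ether cleavage, in which MgBr2 held between the ketone oxygen and the ortho ether oxygen should remove only the 4-methoxybenzyl group next to the carbonyl group and leave the remote benzyl ether and the silyl ether.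

Step 6
Reactants: 9 ortho-hydroxy ketone; 10 (2,4-dimethoxyphenyl)methanol
Product: 11 2,4-dimethoxybenzyl ether of 9
Conditions: PPh3, DIAD, THF, 0 °C to rt
Reagents that add atoms: none
Why: Mitsunobu etherification of the chelated phenol by the electron-rich benzylic alcohol installs the ether CH2 group into which the carbene of step 8 inserts.

Step 7
Reactants: 11 ketone
Product: 12 hydrazone of 11
Conditions: N2H4·H2O, AcOH (cat.), EtOH, 80 °C
Reagents that add atoms: hydrazine, NN
Why: Hydrazone formation by condensation of the diaryl ketone, driven by excess hydrazine and heat because of the two ortho substituents.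

Step 8
Reactants: 12 hydrazone
Product: 14 (2R,3S)-cis-2,3-diaryl-2,3-dihydrobenzofuran (ring E closed), via diazo compound 13 (not isolated)
Conditions: MnO2, CH2Cl2, 0 °C; filtration; Rh2(PTAD)4 (1 mol %, enantiomer that gives the (2R,3S) product), CH2Cl2, −20 °C to rt
Reagents that add atoms: none
Why: Oxidation of the hydrazone to the diaryldiazomethane and rhodium-carbene 1,5-C–H insertion into the benzylic ether CH2 (donor/donor carbene insertion) should close ring E as the cis isomer, the chiral carboxylate ligands of the catalyst setting C-3 as (S) and C-2 as (R).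

Step 9
Reactants: 14 cis-dihydrobenzofuran bromide; 15 2-bromo-3,5-dimethoxybenzaldehyde
Product: 17 diaryl carbinol (both carbinol epimers), via aryllithium 16 (not isolated)
Conditions: t-BuLi (2.0 equiv), THF, −78 °C; then 15, −78 °C; H2O
Reagents that add atoms: none
Why: Bromine–lithium exchange with t-BuLi outruns deprotonation at −78 °C and the aryllithium adds to the aldehyde (1,2-addition), the carbinol epimers converging in step 10.

Step 10
Reactants: 17 diaryl carbinol
Product: 18 diaryl ketone
Conditions: Dess–Martin periodinane, CH2Cl2, rt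
Reagents that add atoms: none
Why: Dess–Martin oxidation of the benzhydrol under near-neutral conditions that should leave the benzyl ether, the silyl ether and ring E untouched.

Step 11
Reactants: 18 diaryl ketone
Product: 19 hydrazone of 18
Conditions: N2H4 (anhydrous), n-BuOH, 110 °C, sealed tube
Reagents that add atoms: hydrazine, NN
Why: Hydrazone formation at a carbonyl group with three ortho substituents, which needs anhydrous hydrazine at high temperature while all other groups are inert to it.

Step 12
Reactants: 19 hydrazone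
Product: 21 bis-cis benzodifuran (ring B closed), via diazo compound 20 (not isolated)
Conditions: MnO2, CH2Cl2, 0 °C; filtration; Rh2(PTAD)4 (1 mol %, enantiomer that leads to the (2S,3S) ring B of 21), CH2Cl2, −20 °C to rt
Reagents that add atoms: none
Why: The same hydrazone oxidation and rhodium-carbene 1,5-C–H insertion, now into the CH2 of the 4-methoxybenzyl ether, should close ring B as the cis isomer, the antipode of the step 8 catalyst setting C-3 of ring B so that ring C lies on the same face of ring A as the 3-aryl group of ring E.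

Step 13
Reactants: 21 bis-cis benzodifuran bromide; 22 2,4-dimethoxybenzaldehyde
Product: 24 benzhydrol on ring C (both carbinol epimers), via aryllithium 23 (not isolated)
Conditions: t-BuLi (2.0 equiv), THF, −78 °C; then 22, −78 °C; H2O
Reagents that add atoms: none
Why: Bromine–lithium exchange at the only aryl bromide and 1,2-addition of the aryllithium to the aldehyde give both carbinol epimers, which is harmless because this carbon becomes trigonal in step 15.

Step 14
Reactants: 24 benzhydrol silyl ether
Product: 25 diol (primary benzylic alcohol on ring A, benzhydrol on ring C)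
Conditions: Bu4NF, THF, 0 °C
Reagents that add atoms: none
Why: Fluoride-mediated desilylation frees the primary alcohol without acid, so the ionisable benzhydrol and the cis-dihydrofurans should stay intact.

Step 15
Reactants: 25 diol
Product: 27 cis,cis nonamethyl ether having ring D closed, via dibromide 26 (not isolated)
Conditions: PPh3, NBS, THF, −20 °C; then slow addition to SmI2 (6 equiv), THF, −78 °C to rt, 2 mM
Reagents that add atoms: none
Why: PPh3/NBS converts both hydroxyl groups into bromides under neutral conditions (Appel-type bromination), and samarium diiodide then reduces the ionisable benzhydryl bromide to a persistent, planar benzhydryl radical and the primary benzylic bromide to a benzyl radical (or benzylsamarium), which combine within the molecule. The closest known reaction type is the Wurtz-type reductive coupling of benzylic halides by SmI2. Ring D is closed by radical–radical recombination (formally a 7-exo-tet closure if the benzylsamarium attacks the benzhydryl bromide), ring C and C-3 of ring B holding the two termini close. The new methine centre is controlled by the substrate: C-3 of ring B fixes ring C below ring A, the 2,4-dimethoxyphenyl group stays on the open face of ring C away from ring A and the incoming CH2, and the methine hydrogen ends in the plane of ring C next to its ortho-methoxy group (least 1,3-allylic strain), which is the (R) configuration; both carbinol epimers converge. The step needs ring closure to outrun dimerisation and simple reduction, which high dilution, slow addition to excess SmI2 and the hindered, persistent benzhydryl radical should secure.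

Step 16
Reactants: 27 cis,cis nonamethyl ether
Product: 28 trans,trans nonamethyl ether
Conditions: CF3CO2H, CH2Cl2, 0 °C to rt
Reagents that add atoms: none
Why: Acid-mediated epimerisation, in which reversible ionisation of each benzylic C-2–O bond (cation stabilised by the methoxyaryl group) and re-closure by the phenol oxygen should turn both cis-dihydrofurans into the more stable trans isomers while C-3 is untouched, so that C-2 of ring B becomes (R) and C-2 of ring E becomes (S).

Step 17
Reactants: 28 trans,trans nonamethyl ether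
Product: 29 CNP0283541.1
Conditions: BBr3, CH2Cl2, −78 °C to rt; then H2O
Reagents that add atoms: none
Why: Lewis-acid cleavage of all nine aryl methyl ethers by BBr3 and hydrolysis of the aryl borates should give the nonaphenol without change at the stereocentres.

Compound list
1 | 3,5-dihydroxybenzyl alcohol | OCc1cc(O)cc(O)c1 | starting material
2 | 4-methoxybenzyl chloride | COc1ccc(CCl)cc1 | starting material
3 | [3,5-bis(4-methoxybenzyloxy)phenyl]methanol | OCc1cc(OCc2ccc(OC)cc2)cc(OCc2ccc(OC)cc2)c1 | intermediate
4 | tert-butyl{[3,5-bis(4-methoxybenzyloxy)benzyl]oxy}dimethylsilane | CC(C)(C)[Si](C)(C)OCc1cc(OCc2ccc(OC)cc2)cc(OCc2ccc(OC)cc2)c1 | intermediate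
5 | {[2,6-dibromo-3,5-bis(4-methoxybenzyloxy)benzyl]oxy}(tert-butyl)dimethylsilane | CC(C)(C)[Si](C)(C)OCc1c(Br)c(OCc2ccc(OC)cc2)cc(OCc2ccc(OC)cc2)c1Br | intermediate
6 | 3,5-dimethoxybenzoyl chloride | COc1cc(OC)cc(C(Cl)=O)c1 | starting material
7 | aryllithium from 5 (one bromine replaced by lithium) | CC(C)(C)[Si](C)(C)OCc1c(Br)c(OCc2ccc(OC)cc2)cc(OCc2ccc(OC)cc2)c1[Li] | intermediate
8 | [3-bromo-2-(tert-butyldimethylsilyloxymethyl)-4,6-bis(4-methoxybenzyloxy)phenyl](3,5-dimethoxyphenyl)methanone | CC(C)(C)[Si](C)(C)OCc1c(Br)c(OCc2ccc(OC)cc2)cc(OCc2ccc(OC)cc2)c1C(=O)c1cc(OC)cc(OC)c1 | intermediate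
9 | [3-bromo-2-(tert-butyldimethylsilyloxymethyl)-6-hydroxy-4-(4-methoxybenzyloxy)phenyl](3,5-dimethoxyphenyl)methanone | CC(C)(C)[Si](C)(C)OCc1c(Br)c(OCc2ccc(OC)cc2)cc(O)c1C(=O)c1cc(OC)cc(OC)c1 | intermediate
10 | (2,4-dimethoxyphenyl)methanol | COc1ccc(CO)c(OC)c1 | starting material
11 | [3-bromo-2-(tert-butyldimethylsilyloxymethyl)-6-(2,4-dimethoxybenzyloxy)-4-(4-methoxybenzyloxy)phenyl](3,5-dimethoxyphenyl)methanone | CC(C)(C)[Si](C)(C)OCc1c(Br)c(OCc2ccc(OC)cc2)cc(OCc2ccc(OC)cc2OC)c1C(=O)c1cc(OC)cc(OC)c1 | intermediate
12 | hydrazone of 11 | CC(C)(C)[Si](C)(C)OCc1c(Br)c(OCc2ccc(OC)cc2)cc(OCc2ccc(OC)cc2OC)c1C(=NN)c1cc(OC)cc(OC)c1 | intermediate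
13 | diaryldiazomethane from 12 | CC(C)(C)[Si](C)(C)OCc1c(Br)c(OCc2ccc(OC)cc2)cc(OCc2ccc(OC)cc2OC)c1C(=[N+]=[N-])c1cc(OC)cc(OC)c1 | intermediate
14 | (2R,3S)-5-bromo-4-(tert-butyldimethylsilyloxymethyl)-2-(2,4-dimethoxyphenyl)-3-(3,5-dimethoxyphenyl)-6-(4-methoxybenzyloxy)-2,3-dihydrobenzofuran (cis) | COc1ccc(COc2cc3c(c(CO[Si](C)(C)C(C)(C)C)c2Br)[C@H](c2cc(OC)cc(OC)c2)[C@H](c2ccc(OC)cc2OC)O3)cc1 | intermediate
15 | 2-bromo-3,5-dimethoxybenzaldehyde | COc1cc(OC)c(Br)c(C=O)c1 | starting material
16 | 5-lithio analogue of 14 | COc1ccc(COc2cc3c(c(CO[Si](C)(C)C(C)(C)C)c2[Li])[C@H](c2cc(OC)cc(OC)c2)[C@H](c2ccc(OC)cc2OC)O3)cc1 | intermediate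
17 | (2-bromo-3,5-dimethoxyphenyl)[(2R,3S)-4-(tert-butyldimethylsilyloxymethyl)-2-(2,4-dimethoxyphenyl)-3-(3,5-dimethoxyphenyl)-6-(4-methoxybenzyloxy)-2,3-dihydrobenzofuran-5-yl]methanol, both carbinol epimers | COc1ccc(COc2cc3c(c(CO[Si](C)(C)C(C)(C)C)c2C(O)c2cc(OC)cc(OC)c2Br)[C@H](c2cc(OC)cc(OC)c2)[C@H](c2ccc(OC)cc2OC)O3)cc1 | intermediate
18 | methanone corresponding to 17 | COc1ccc(COc2cc3c(c(CO[Si](C)(C)C(C)(C)C)c2C(=O)c2cc(OC)cc(OC)c2Br)[C@H](c2cc(OC)cc(OC)c2)[C@H](c2ccc(OC)cc2OC)O3)cc1 | intermediate
19 | hydrazone of 18 | COc1ccc(COc2cc3c(c(CO[Si](C)(C)C(C)(C)C)c2C(=NN)c2cc(OC)cc(OC)c2Br)[C@H](c2cc(OC)cc(OC)c2)[C@H](c2ccc(OC)cc2OC)O3)cc1 | intermediate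
20 | diaryldiazomethane from 19 | COc1ccc(COc2cc3c(c(CO[Si](C)(C)C(C)(C)C)c2C(=[N+]=[N-])c2cc(OC)cc(OC)c2Br)[C@H](c2cc(OC)cc(OC)c2)[C@H](c2ccc(OC)cc2OC)O3)cc1 | intermediate
21 | bis-cis 2,3,5,6-tetrahydrobenzo[1,2-b:5,4-b']difuran: ring B (2S,3S) with 2-(4-methoxyphenyl) and 3-(2-bromo-3,5-dimethoxyphenyl); ring E (2R,3S) with 2-(2,4-dimethoxyphenyl) and 3-(3,5-dimethoxyphenyl); CH2OTBS on ring A between the two C-3 atoms | COc1ccc([C@H]2Oc3cc4c(c(CO[Si](C)(C)C(C)(C)C)c3[C@H]2c2cc(OC)cc(OC)c2Br)[C@H](c2cc(OC)cc(OC)c2)[C@H](c2ccc(OC)cc2OC)O4)cc1 | intermediate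
22 | 2,4-dimethoxybenzaldehyde | COc1ccc(C=O)c(OC)c1 | starting material
23 | aryllithium from 21 (ring C bromine replaced by lithium) | COc1ccc([C@H]2Oc3cc4c(c(CO[Si](C)(C)C(C)(C)C)c3[C@H]2c2cc(OC)cc(OC)c2[Li])[C@H](c2cc(OC)cc(OC)c2)[C@H](c2ccc(OC)cc2OC)O4)cc1 | intermediate
24 | analogue of 21 in which the ring C bromine is replaced by CH(OH)(2,4-dimethoxyphenyl), both carbinol epimers; ring B (2S,3R), ring E (2R,3S) | COc1ccc([C@H]2Oc3cc4c(c(CO[Si](C)(C)C(C)(C)C)c3[C@H]2c2cc(OC)cc(OC)c2C(O)c2ccc(OC)cc2OC)[C@H](c2cc(OC)cc(OC)c2)[C@H](c2ccc(OC)cc2OC)O4)cc1 | intermediate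
25 | diol from 24 (CH2OH on ring A), both carbinol epimers | COc1ccc([C@H]2Oc3cc4c(c(CO)c3[C@H]2c2cc(OC)cc(OC)c2C(O)c2ccc(OC)cc2OC)[C@H](c2cc(OC)cc(OC)c2)[C@H](c2ccc(OC)cc2OC)O4)cc1 | intermediate
26 | dibromide from 25 (CH2Br on ring A, CHBr(2,4-dimethoxyphenyl) on ring C) | COc1ccc([C@H]2Oc3cc4c(c(CBr)c3[C@H]2c2cc(OC)cc(OC)c2C(Br)c2ccc(OC)cc2OC)[C@H](c2cc(OC)cc(OC)c2)[C@H](c2ccc(OC)cc2OC)O4)cc1 | intermediate
27 | nonamethyl ether of the target skeleton with ring D closed; ring B (2S,3R)-cis, ring D methine (R), ring E (2R,3S)-cis | COc1ccc([C@H]2Oc3cc4c(c5c3[C@H]2c2cc(OC)cc(OC)c2[C@@H](c2ccc(OC)cc2OC)C5)[C@H](c2cc(OC)cc(OC)c2)[C@H](c2ccc(OC)cc2OC)O4)cc1 | intermediate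
28 | nonamethyl ether of the target; ring B (2R,3R)-trans, ring D methine (R), ring E (2S,3S)-trans | COc1ccc([C@@H]2Oc3cc4c(c5c3[C@H]2c2cc(OC)cc(OC)c2[C@@H](c2ccc(OC)cc2OC)C5)[C@H](c2cc(OC)cc(OC)c2)[C@@H](c2ccc(OC)cc2OC)O4)cc1 | intermediate
29 | CNP0283541.1, nonaphenol; ring B (2R,3R), ring D methine (R), ring E (2S,3S) | Oc1ccc([C@@H]2Oc3cc4c(c5c3[C@H]2c2cc(O)cc(O)c2[C@@H](c2ccc(O)cc2O)C5)[C@H](c2cc(O)cc(O)c2)[C@@H](c2ccc(O)cc2O)O4)cc1 | target

Total step count: 17. Longest linear sequence: 17 steps (1 to 29); 2, 6, 10, 15 and 22 are bought and enter directly.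

Steps most likely to fail

Step 15. After the first electron transfer the radical pair may be reduced on to organosamarium species and protonated, or may couple between molecules. The bromination stage may instead close an eight-membered ether between the two oxygens, and facial control at the benzhydryl carbon may be incomplete. The fallback replaces the reductive union by a polar alkylation with a removable sulfonyl group; it sets out from 21 and comes back at 27. Bu4NF should give the primary alcohol F1, and PPh3/NBS the benzylic bromide F2. PhSO2Na in DMF should then give the benzylic phenyl sulfone F3. Deprotonation of the sulfone with n-BuLi, bromine–lithium exchange with t-BuLi and addition of 22 should give the hydroxy sulfone F4. PPh3/NBS followed by LiN(SiMe3)2 should turn the benzhydrol into its ionisable bromide and let the α-sulfonyl carbanion alkylate it within the molecule, with the same facial preference, to the cyclic sulfone F5. Mg in MeOH should then remove the sulfonyl group reductively to give 27.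

Step 11. The condensation with hydrazine may stall at the carbonyl group shielded by three ortho substituents, or the forcing conditions may erode the silyl ether. The fallback avoids the ketone; it sets out from 14 and comes back at 19, leaving out 17 and 18. The aryllithium 16 is added to 2-bromo-3,5-dimethoxybenzonitrile F6 (from 15 with iodine in aqueous ammonia), which after a methanol quench should give the N-unsubstituted ketimine F7. Transimination of F7 with hydrazine in EtOH, far easier than carbonyl condensation, should give 19.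

Step 17. Lewis-acid ionisation of the benzylic C-2–O bonds of rings B and E during the ether cleavage may open the dihydrofuran rings and let the cations alkylate neighbouring phenol rings. The fallback sets out from 28 and comes back at 29: nucleophilic demethylation by sodium ethanethiolate in DMF at 130 °C (substitution at the methyl carbons) avoids Lewis acids altogether; no new compound is made (F0).

Further compounds
F1 | step 15 | primary alcohol from 21 (CH2OH on ring A, ring C bromide kept) | COc1ccc([C@H]2Oc3cc4c(c(CO)c3[C@H]2c2cc(OC)cc(OC)c2Br)[C@H](c2cc(OC)cc(OC)c2)[C@H](c2ccc(OC)cc2OC)O4)cc1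
F2 | step 15 | benzylic bromide from F1 (CH2Br on ring A) | COc1ccc([C@H]2Oc3cc4c(c(CBr)c3[C@H]2c2cc(OC)cc(OC)c2Br)[C@H](c2cc(OC)cc(OC)c2)[C@H](c2ccc(OC)cc2OC)O4)cc1
F3 | step 15 | benzylic phenyl sulfone (CH2SO2Ph on ring A) | COc1ccc([C@H]2Oc3cc4c(c(CS(=O)(=O)c5ccccc5)c3[C@H]2c2cc(OC)cc(OC)c2Br)[C@H](c2cc(OC)cc(OC)c2)[C@H](c2ccc(OC)cc2OC)O4)cc1
F4 | step 15 | hydroxy sulfone (CH2SO2Ph on ring A, CH(OH)(2,4-dimethoxyphenyl) on ring C), both carbinol epimers | COc1ccc([C@H]2Oc3cc4c(c(CS(=O)(=O)c5ccccc5)c3[C@H]2c2cc(OC)cc(OC)c2C(O)c2ccc(OC)cc2OC)[C@H](c2cc(OC)cc(OC)c2)[C@H](c2ccc(OC)cc2OC)O4)cc1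
F5 | step 15 | cyclic sulfone (27 carrying a phenylsulfonyl group on the ring D CH carbon next to ring A) | COc1ccc([C@H]2Oc3cc4c(c5c3[C@H]2c2cc(OC)cc(OC)c2[C@@H](c2ccc(OC)cc2OC)C5S(=O)(=O)c2ccccc2)[C@H](c2cc(OC)cc(OC)c2)[C@H](c2ccc(OC)cc2OC)O4)cc1
F6 | step 11 | 2-bromo-3,5-dimethoxybenzonitrile | COc1cc(OC)c(Br)c(C#N)c1
F7 | step 11 | N-unsubstituted ketimine corresponding to 18 | COc1ccc(COc2cc3c(c(CO[Si](C)(C)C(C)(C)C)c2C(=N)c2cc(OC)cc(OC)c2Br)[C@H](c2cc(OC)cc(OC)c2)[C@H](c2ccc(OC)cc2OC)O3)cc1
F0 | step 17 | none | none
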